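**Retrosynthetic overview**
1. Target 17 ⇐ hydrogenolysis of its heptabenzyl ether 16.
2. Lower C-ring: the 3α-OH and 4β-OH C–O bonds come from anti-hydrolysis of a 3,4-epoxide lying cis to the 2-aryl group (from flav-3-ene 13 via its bromohydrin). The O1–C2 bond of 13 comes from an enantioselective cyclodehydration of chalcol 12, which is the key C–O ring closure.
3. Chalcol 12 ⇐ chalcone 11 ⇐ ketone 9 + 3,4-bis(benzyloxy)benzaldehyde 10.
4. Interflavanyl C4–C6 bond: arylative opening of upper epoxide 8 by acetophenone 2 (para to its OH), giving 4β-aryl/3α-OH.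
5. Upper C-ring (formed first): epoxide 8 ⇐ flav-3-ene 6 ⇐ the same key C–O cyclodehydration of chalcol 5 ⇐ chalcone 4 ⇐ 2 + 3; 2 ⇐ gallacetophenone 1.

Assumption: the sense of induction of the new cyclisation (steps 4 and 9) has to be fixed by one screening run; the catalyst enantiomer used is the one that gives the (2S)-chromene.

**Route**

Step 1
Reactants: 1 1-(2,3,4-trihydroxyphenyl)ethan-1-one (gallacetophenone)
Product: 2 1-[3,4-bis(benzyloxy)-2-hydroxyphenyl]ethan-1-one
Conditions: BnBr (2.1 equiv), K2CO3 (2.2 equiv), acetone, reflux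
Reagents that add atoms: benzyl bromide, BrCc1ccccc1
Why: Williamson etherification; the 2-OH is chelated to the ketone carbonyl and far less nucleophilic, so only the 4- and 3-phenoxides are benzylated.

Step 2
Reactants: 2 1-[3,4-bis(benzyloxy)-2-hydroxyphenyl]ethan-1-one; 3 4-(benzyloxy)benzaldehyde
Product: 4 (E)-1-[3,4-bis(benzyloxy)-2-hydroxyphenyl]-3-[4-(benzyloxy)phenyl]prop-2-en-1-one
Conditions: KOH (50% aq), EtOH, 23 °C, 48 h; then dilute HCl to pH 5
Reagents that add atoms: none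
Why: Claisen–Schmidt aldol condensation of a methyl ketone with a non-enolisable aldehyde gives the (E)-2′-hydroxychalcone.

Step 3
Reactants: 4 (E)-1-[3,4-bis(benzyloxy)-2-hydroxyphenyl]-3-[4-(benzyloxy)phenyl]prop-2-en-1-one
Product: 5 rac-(E)-1-[3,4-bis(benzyloxy)-2-hydroxyphenyl]-3-[4-(benzyloxy)phenyl]prop-2-en-1-ol
Conditions: NaBH4, CeCl3·7H2O, MeOH/THF, −20 °C; NaHCO3 work-up, crude solid used without chromatography
Reagents that add atoms: none
Why: Luche reduction gives clean 1,2-reduction of the enone; the carbinol centre is left racemic on purpose because it is erased in step 4.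

Step 4
Reactants: 5 rac-(E)-1-[3,4-bis(benzyloxy)-2-hydroxyphenyl]-3-[4-(benzyloxy)phenyl]prop-2-en-1-ol
Product: 6 (2S)-7,8-bis(benzyloxy)-2-[4-(benzyloxy)phenyl]-2H-chromene
Conditions: 3,3′-bis(2,4,6-triisopropylphenyl)-BINOL N-triflylphosphoramide (5 mol %, enantiomer giving (2S)-6), 5 Å MS, toluene, −60 °C; Et3N quench
Reagents that add atoms: none
Why: Proposed new method: enantioconvergent cyclodehydration of a 2′-hydroxychalcol, in which the chiral acid ionises the racemic doubly activated benzylic/allylic alcohol to a 1-(2-hydroxyaryl)-3-arylallyl cation (protonated vinyl o-quinone methide) held as a contact ion pair, the phosphoramide anion hydrogen-bonds the phenol OH and acts as general base while the phenol oxygen closes onto the cinnamyl terminus (6-endo SN1′/oxa-6π), so the O1–C2 bond and the C2 centre form inside the chiral pocket and both alcohol enantiomers converge on one chromene; the closest known reaction types are chiral N-triflylphosphoramide-catalysed intramolecular allylic etherification to 2H-chromenes via contact ion pairs, chiral phosphoric acid catalysis of o-quinone methides, and the racemic acid-mediated cyclodehydration of 2′-hydroxychalcols to flav-3-enes.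

Step 5
Reactants: 6 (2S)-7,8-bis(benzyloxy)-2-[4-(benzyloxy)phenyl]-2H-chromene
Product: 8 (2R,3R,4R)-7,8-bis(benzyloxy)-2-[4-(benzyloxy)phenyl]-3,4-epoxychromane (oxirane cis to the 2-aryl group), via trans-bromohydrin 7 (not isolated)
Conditions: NBS (1.05 equiv), THF/H2O (10:1), −10 °C; then powdered KOH (3 equiv), 0 °C; cold Et2O/Et3N work-up, used at once
Reagents that add atoms: water, O; N-bromosuccinimide, O=C1CCC(=O)N1Br (its Br stays only in intermediate 7)
Why: Bromohydrin formation then intramolecular Williamson closure: Br+ adds to C3 anti to the 2-aryl group, water captures the 7-alkoxy-stabilised C4 cation anti to bromine, and the C4 alkoxide then inverts C3, which places the oxirane on the face of the 2-aryl group and fixes the 3α (2,3-cis) oxygen.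

Step 6
Reactants: 8 (2R,3R,4R)-7,8-bis(benzyloxy)-2-[4-(benzyloxy)phenyl]-3,4-epoxychromane; 2 1-[3,4-bis(benzyloxy)-2-hydroxyphenyl]ethan-1-one
Product: 9 1-[3,4-bis(benzyloxy)-5-{(2R,3R,4R)-7,8-bis(benzyloxy)-2-[4-(benzyloxy)phenyl]-3-hydroxychroman-4-yl}-2-hydroxyphenyl]ethan-1-one (2,3-cis-3,4-trans)
Conditions: 2 (6 equiv, excess recovered), HFIP/CH2Cl2 (1:2), −20 °C, slow addition of 8
Reagents that add atoms: none
Why: Friedel–Crafts-type arylative epoxide opening: HFIP ionises the strained p-alkoxybenzylic C4–O bond, the only activated position of 2 is C5 (para to OH, ortho to OBn), and attack anti to the C3 oxygen on the face opposite the 2-aryl group gives the 4β-aryl adduct, as is general for 2,3-cis-flavan C4 cations.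

Step 7
Reactants: 9 ketone from step 6; 10 3,4-bis(benzyloxy)benzaldehyde
Product: 11 (E)-1-[3,4-bis(benzyloxy)-5-{(2R,3R,4R)-7,8-bis(benzyloxy)-2-[4-(benzyloxy)phenyl]-3-hydroxychroman-4-yl}-2-hydroxyphenyl]-3-[3,4-bis(benzyloxy)phenyl]prop-2-en-1-one
Conditions: 10 (1.3 equiv), KOH (50% aq), EtOH/THF, 23–40 °C; then dilute HCl to pH 5
Reagents that add atoms: none
Why: Claisen–Schmidt condensation as in step 2; the upper unit has no free 4′-OH, so base cannot epimerise C2 through a quinone methide.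

Step 8
Reactants: 11 chalcone from step 7
Product: 12 (E)-1-[3,4-bis(benzyloxy)-5-{(2R,3R,4R)-7,8-bis(benzyloxy)-2-[4-(benzyloxy)phenyl]-3-hydroxychroman-4-yl}-2-hydroxyphenyl]-3-[3,4-bis(benzyloxy)phenyl]prop-2-en-1-ol (1:1 carbinol epimers)
Conditions: NaBH4, CeCl3·7H2O, MeOH/THF, −20 °C; NaHCO3 work-up, crude used
Reagents that add atoms: none
Why: Luche 1,2-reduction as in step 3; the carbinol configuration is irrelevant because it is erased in step 9.

Step 9
Reactants: 12 allylic alcohol from step 8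
Product: 13 (2R,3R,4R)-7,8-bis(benzyloxy)-2-[4-(benzyloxy)phenyl]-4-{(2S)-7,8-bis(benzyloxy)-2-[3,4-bis(benzyloxy)phenyl]-2H-chromen-6-yl}chroman-3-ol
Conditions: N-triflylphosphoramide of step 4 (5–10 mol %, of the hand that gives 13), 5 Å MS, toluene, −60 °C; Et3N quench
Reagents that add atoms: none
Why: Proposed new method: the same enantioconvergent chiral-acid cyclodehydration as in step 4 (ionisation to the ion-paired hydroxyaryl-allyl cation, then catalyst-directed O1–C2 closure), here setting the lower C2 under catalyst control while the upper stereocentres are remote from the reacting termini; the closest known reaction types are chiral N-triflylphosphoramide-catalysed intramolecular allylic etherification to 2H-chromenes and racemic acid-mediated flav-3-ene formation from 2′-hydroxychalcols.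

Step 10
Reactants: 13 chromene from step 9
Product: 16 (2R,3R,4S)-7,8-bis(benzyloxy)-2-[3,4-bis(benzyloxy)phenyl]-6-{(2R,3R,4R)-7,8-bis(benzyloxy)-2-[4-(benzyloxy)phenyl]-3-hydroxychroman-4-yl}chromane-3,4-diol, via trans-bromohydrin 14 (not isolated), via cis-epoxide 15 (not isolated)
Conditions: NBS (1.05 equiv), THF/H2O (10:1), −10 °C; KOH (3 equiv), 0 °C; then aq. NaH2PO4 to pH 5, 23 °C
Reagents that add atoms: water, O; N-bromosuccinimide, O=C1CCC(=O)N1Br (its Br stays only in intermediate 14)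
Why: The bromohydrin–epoxide relay of step 5 sets the lower 3α-oxygen, and buffered hydrolysis of the p-alkoxybenzylic epoxide then delivers water to C4 anti to the C3 oxygen (axial attack on the half-chair anchored by the equatorial 2-aryl group), giving the 2,3-cis-3,4-trans diol with 4β-OH.

Step 11
Reactants: 16 heptabenzyl ether from step 10
Product: 17 (2R,3R,4S)-2-(3,4-dihydroxyphenyl)-6-[(2R,3R,4S)-3,7,8-trihydroxy-2-(4-hydroxyphenyl)chroman-4-yl]chromane-3,4,7,8-tetrol
Conditions: H2 (1 atm), 20% Pd(OH)2/C, EtOAc/MeOH (1:1), 23 °C, monitored and stopped at full debenzylation; Sephadex LH-20 (EtOH)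
Reagents that add atoms: none
Why: Hydrogenolysis of the seven aryl benzyl ethers under neutral conditions, where aryl O–benzyl cleavage is much faster than loss of the secondary benzylic 4-OH; no stereocentre is touched.

**Compound list**

1 | 1-(2,3,4-trihydroxyphenyl)ethan-1-one (gallacetophenone) | CC(=O)c1ccc(O)c(O)c1O | starting material
2 | 1-[3,4-bis(benzyloxy)-2-hydroxyphenyl]ethan-1-one | CC(=O)c1ccc(OCc2ccccc2)c(OCc2ccccc2)c1O | intermediate
3 | 4-(benzyloxy)benzaldehyde | O=Cc1ccc(OCc2ccccc2)cc1 | starting material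
4 | (E)-1-[3,4-bis(benzyloxy)-2-hydroxyphenyl]-3-[4-(benzyloxy)phenyl]prop-2-en-1-one | O=C(/C=C/c1ccc(OCc2ccccc2)cc1)c1ccc(OCc2ccccc2)c(OCc2ccccc2)c1O | intermediate
5 | rac-(E)-1-[3,4-bis(benzyloxy)-2-hydroxyphenyl]-3-[4-(benzyloxy)phenyl]prop-2-en-1-ol | OC(/C=C/c1ccc(OCc2ccccc2)cc1)c1ccc(OCc2ccccc2)c(OCc2ccccc2)c1O | intermediate
6 | (2S)-7,8-bis(benzyloxy)-2-[4-(benzyloxy)phenyl]-2H-chromene (aryl α, as in 2R-flavan-3-ols) | O1c2c(OCc3ccccc3)c(OCc3ccccc3)ccc2C=C[C@H]1c1ccc(OCc2ccccc2)cc1 | intermediate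
7 | (2R,3S,4R)-7,8-bis(benzyloxy)-2-[4-(benzyloxy)phenyl]-3-bromochroman-4-ol (2,3-trans-3,4-trans) | O1[C@H](c2ccc(OCc3ccccc3)cc2)[C@@H](Br)[C@H](O)c2ccc(OCc3ccccc3)c(OCc3ccccc3)c12 | intermediate
8 | (2R,3R,4R)-7,8-bis(benzyloxy)-2-[4-(benzyloxy)phenyl]-3,4-epoxychromane (oxirane cis to 2-aryl) | O1[C@H](c2ccc(OCc3ccccc3)cc2)[C@@H]4O[C@@H]4c2ccc(OCc3ccccc3)c(OCc3ccccc3)c12 | intermediate
9 | 1-[3,4-bis(benzyloxy)-5-{(2R,3R,4R)-7,8-bis(benzyloxy)-2-[4-(benzyloxy)phenyl]-3-hydroxychroman-4-yl}-2-hydroxyphenyl]ethan-1-one (2,3-cis-3,4-trans) | O1[C@H](c2ccc(OCc3ccccc3)cc2)[C@H](O)[C@@H](c2cc(C(C)=O)c(O)c(OCc3ccccc3)c2OCc2ccccc2)c2ccc(OCc3ccccc3)c(OCc3ccccc3)c12 | intermediate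
10 | 3,4-bis(benzyloxy)benzaldehyde | O=Cc1ccc(OCc2ccccc2)c(OCc2ccccc2)c1 | starting material
11 | (E)-chalcone of 9 with 10 (name as in step 7) | O1[C@H](c2ccc(OCc3ccccc3)cc2)[C@H](O)[C@@H](c2cc(C(=O)/C=C/c3ccc(OCc4ccccc4)c(OCc4ccccc4)c3)c(O)c(OCc3ccccc3)c2OCc2ccccc2)c2ccc(OCc3ccccc3)c(OCc3ccccc3)c12 | intermediate
12 | allylic alcohol of 11 (name as in step 8; 1:1 carbinol epimers) | O1[C@H](c2ccc(OCc3ccccc3)cc2)[C@H](O)[C@@H](c2cc(C(O)/C=C/c3ccc(OCc4ccccc4)c(OCc4ccccc4)c3)c(O)c(OCc3ccccc3)c2OCc2ccccc2)c2ccc(OCc3ccccc3)c(OCc3ccccc3)c12 | intermediate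
13 | (2R,3R,4R)-7,8-bis(benzyloxy)-2-[4-(benzyloxy)phenyl]-4-{(2S)-7,8-bis(benzyloxy)-2-[3,4-bis(benzyloxy)phenyl]-2H-chromen-6-yl}chroman-3-ol | O1[C@H](c2ccc(OCc3ccccc3)cc2)[C@H](O)[C@@H](c2cc3C=C[C@@H](c4ccc(OCc5ccccc5)c(OCc5ccccc5)c4)Oc3c(OCc3ccccc3)c2OCc2ccccc2)c2ccc(OCc3ccccc3)c(OCc3ccccc3)c12 | intermediate
14 | trans-bromohydrin of 13: lower unit (2R,3S,4R)-3-bromo-4-hydroxy, upper unit as in 13 | O1[C@H](c2ccc(OCc3ccccc3)cc2)[C@H](O)[C@@H](c2cc3[C@@H](O)[C@H](Br)[C@@H](c4ccc(OCc5ccccc5)c(OCc5ccccc5)c4)Oc3c(OCc3ccccc3)c2OCc2ccccc2)c2ccc(OCc3ccccc3)c(OCc3ccccc3)c12 | intermediate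
15 | cis-epoxide: lower unit (2R,3R,4R)-3,4-epoxy (oxirane cis to 2-aryl), upper unit as in 13 | O1[C@H](c2ccc(OCc3ccccc3)cc2)[C@H](O)[C@@H](c2cc3[C@H]4O[C@H]4[C@@H](c4ccc(OCc5ccccc5)c(OCc5ccccc5)c4)Oc3c(OCc3ccccc3)c2OCc2ccccc2)c2ccc(OCc3ccccc3)c(OCc3ccccc3)c12 | intermediate
16 | heptabenzyl ether of the target: lower unit (2R,3R,4S)-3,4-diol (2,3-cis-3,4-trans), upper unit (2R,3R,4R) | O1[C@H](c2ccc(OCc3ccccc3)cc2)[C@H](O)[C@@H](c2cc3[C@H](O)[C@@H](O)[C@@H](c4ccc(OCc5ccccc5)c(OCc5ccccc5)c4)Oc3c(OCc3ccccc3)c2OCc2ccccc2)c2ccc(OCc3ccccc3)c(OCc3ccccc3)c12 | intermediate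
17 | (2R,3R,4S)-2-(3,4-dihydroxyphenyl)-6-[(2R,3R,4S)-3,7,8-trihydroxy-2-(4-hydroxyphenyl)chroman-4-yl]chromane-3,4,7,8-tetrol (CNP0275688.1) | Oc1ccc([C@H]2Oc3c(ccc(O)c3O)[C@H](c3cc4c(c(O)c3O)O[C@H](c3ccc(O)c(O)c3)[C@H](O)[C@H]4O)[C@H]2O)cc1 | target

The upper C4 descriptor changes from R (benzylated compounds 9–16) to S (17) only because the CIP priorities change on debenzylation; the 4β geometry is unchanged.

**Totals**
Total step count: 11. Longest linear sequence: 11 (1 → 17).

**Three steps most likely to fail**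

Step 4 (new cyclodehydration; enantioselectivity and product racemisation by re-ionisation are untested). The fallback sets out from chalcol 5 and returns at chromene 6. Chalcol 5 is cyclised with an achiral acid (PPTS 5 mol %, toluene, 23 °C, the classical flav-3-ene synthesis) to the racemate, that is 6 together with its (2R)-enantiomer F1. The enantiomers are separated by preparative SFC on an amylose tris(3,5-dimethylphenylcarbamate) phase. F1 is racemised with catalytic TFA in CH2Cl2 through reversible C2–O ionisation and recycled.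

Step 6 (the acetyl group lowers the nucleophilicity of 2, so Meinwald rearrangement of 8 to the flavan-3-one and self-condensation through the flavan A-ring can compete). The fallback sets out from epoxide 8 and returns at 9. Epoxide 8 is opened at C4 by benzyl mercaptan (BnSH, cat. Et3N, THF, 0 °C, SN2 with inversion) to the bench-stable (2R,3S,4S)-4β-benzylsulfanyl-flavan-3-ol F2. Thiophilic activation of F2 with AgBF4 (THF, 0 °C) in the presence of excess 2 forms the same C4–aryl bond under neutral conditions; this is an established interflavanyl coupling of 4-thio-flavan-3-ols.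

Step 9 (the new method on a large, acid-sensitive substrate). The fallback sets out from 12 and returns at 13. Cyclodehydration of 12 with PPTS (5 mol %, toluene, 23 °C) gives 13 together with its lower-unit C2 epimer F3 in about 1:1 ratio. These are diastereomers and are separated by ordinary silica chromatography or HPLC. F3 is re-equilibrated with catalytic TFA and recycled.

**Further compounds**
F1 | step 4 | (2R)-7,8-bis(benzyloxy)-2-[4-(benzyloxy)phenyl]-2H-chromene (enantiomer of 6) | O1c2c(OCc3ccccc3)c(OCc3ccccc3)ccc2C=C[C@@H]1c1ccc(OCc2ccccc2)cc1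
F2 | step 6 | (2R,3S,4S)-4-(benzylsulfanyl)-7,8-bis(benzyloxy)-2-[4-(benzyloxy)phenyl]chroman-3-ol | O1[C@H](c2ccc(OCc3ccccc3)cc2)[C@H](O)[C@@H](SCc2ccccc2)c2ccc(OCc3ccccc3)c(OCc3ccccc3)c12
F3 | step 9 | lower-unit (2R)-epimer of 13 | O1[C@H](c2ccc(OCc3ccccc3)cc2)[C@H](O)[C@@H](c2cc3C=C[C@H](c4ccc(OCc5ccccc5)c(OCc5ccccc5)c4)Oc3c(OCc3ccccc3)c2OCc2ccccc2)c2ccc(OCc3ccccc3)c(OCc3ccccc3)c12
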